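**Retrosynthetic overview**
- The target comes from its 2',4'-di-O-benzyl ether by neutral hydrogenolysis, which does not touch the five methyl ethers.
- Ring C (the pyranone) is the only ring built and it is closed last, by oxidative cyclisation of a 2'-hydroxychalcone. Rings A and B are bought as benzene rings.
- The chalcone C(alpha)–C(beta) bond comes from an intermolecular Claisen–Schmidt aldol condensation of a ring A methyl ketone with a ring B aldehyde.
- The ring A ketone comes from 2,3,4-trimethoxybenzaldehyde: CHO to OH (Baeyer–Villiger), O-methylation, formylation, CHO to OH again, then acylation of the last free ring carbon.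
- The ring B aldehyde comes from 2,4-dihydroxybenzaldehyde: double benzylation, CHO to OH, O-methylation, Vilsmeier formylation.

**Assumption:** the target is a planar flavone with no stereocentre, so it is achiral and needs no enantiocontrol. The only stereo-element on the route is the E alkene of the chalcone, which disappears when ring C is closed.

**Ring A fragment**

Step 1
Reactants: 1 2,3,4-trimethoxybenzaldehyde
Product: 3 2,3,4-trimethoxyphenol, via aryl formate 2 (not isolated)
Conditions: mCPBA (1.2 equiv), CH2Cl2, 0 °C to rt; aqueous wash; then HCl (cat.), MeOH, rt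
Reagents that add atoms: mCPBA, OOC(=O)c1cccc(Cl)c1
Why: In this Baeyer–Villiger oxidation the aryl group, activated by ortho and para OMe, migrates in preference to H, and acid-catalysed methanolysis then frees the phenol from formate 2; no stereocentre is formed.

Step 2
Reactants: 3 2,3,4-trimethoxyphenol
Product: 4 1,2,3,4-tetramethoxybenzene
Conditions: MeI (1.5 equiv), K2CO3 (2 equiv), acetone, reflux
Reagents that add atoms: iodomethane, CI
Why: This is a Williamson ether synthesis (SN2 of the phenolate on MeI), and the phenol is the only nucleophilic site.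

Step 3
Reactants: 4 1,2,3,4-tetramethoxybenzene
Product: 6 2,3,4,5-tetramethoxybenzaldehyde, via aryl iminium salt 5 (not isolated)
Conditions: POCl3 (2 equiv), DMF, 0 to 80 °C; then ice-water
Reagents that add atoms: DMF, CN(C)C=O; water, O
Why: In this Vilsmeier–Haack formylation the two free positions of symmetric 4 are equivalent and each is ortho/para to OMe, so one regioisomer forms, and the iminium/aldehyde group deactivates the ring against a second attack.

Step 4
Reactants: 6 2,3,4,5-tetramethoxybenzaldehyde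
Product: 8 2,3,4,5-tetramethoxyphenol, via aryl formate 7 (not isolated)
Conditions: mCPBA (1.2 equiv), CH2Cl2, 0 °C to rt; aqueous wash; then HCl (cat.), MeOH, rt, under N2
Reagents that add atoms: mCPBA, OOC(=O)c1cccc(Cl)c1
Why: This is a Baeyer–Villiger oxidation with aryl migration, and the very electron-rich phenol stays masked as formate 7 while oxidant is present and is released only afterwards by transesterification.

Step 5
Reactants: 8 2,3,4,5-tetramethoxyphenol
Product: 11 1-(2-hydroxy-3,4,5,6-tetramethoxyphenyl)ethan-1-one, via aryl acetate 9 (not isolated), via difluoroboron chelate 10 (not isolated)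
Conditions: Ac2O (1.5 equiv), BF3·OEt2 (3 equiv), 0 to 70 °C, 2 h; then H2O/MeOH, 60 °C
Reagents that add atoms: acetic anhydride, CC(=O)OC(C)=O
Why: O-acetylation is followed by a BF3-promoted Fries rearrangement (Friedel–Crafts C-acylation) that can only reach the single unsubstituted carbon, ortho to the oxygen, and the six-membered BF2 chelate pulls the reaction to the ortho-hydroxy ketone.

**Ring B fragment**

Step 6
Reactants: 12 2,4-dihydroxybenzaldehyde
Product: 13 2,4-bis(benzyloxy)benzaldehyde
Conditions: BnBr (2.4 equiv), K2CO3 (3 equiv), DMF, 70 °C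
Reagents that add atoms: benzyl bromide, BrCc1ccccc1
Why: This is a double Williamson ether synthesis, and warm DMF with excess base also alkylates the hydrogen-bonded 2-OH.

Step 7
Reactants: 13 2,4-bis(benzyloxy)benzaldehyde
Product: 15 2,4-bis(benzyloxy)phenol, via aryl formate 14 (not isolated)
Conditions: mCPBA (1.2 equiv), CH2Cl2, 0 °C to rt; aqueous wash; then HCl (cat.), MeOH, rt
Reagents that add atoms: mCPBA, OOC(=O)c1cccc(Cl)c1
Why: In this Baeyer–Villiger oxidation the ortho/para-dialkoxyaryl group migrates cleanly, and benzyl ethers are inert to both the peracid and the catalytic-acid methanolysis.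

Step 8
Reactants: 15 2,4-bis(benzyloxy)phenol
Product: 16 2,4-bis(benzyloxy)-1-methoxybenzene
Conditions: MeI (1.5 equiv), K2CO3 (2 equiv), acetone, reflux
Reagents that add atoms: iodomethane, CI
Why: This Williamson ether synthesis places the only methyl group of ring B on the oxygen that becomes 5'-OMe.

Step 9
Reactants: 16 2,4-bis(benzyloxy)-1-methoxybenzene
Product: 18 2,4-bis(benzyloxy)-5-methoxybenzaldehyde, via aryl iminium salt 17 (not isolated)
Conditions: POCl3 (1.5 equiv), DMF, 0 to 60 °C; then ice-water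
Reagents that add atoms: DMF, CN(C)C=O; water, O
Why: This Vilsmeier–Haack formylation goes to C5, which is para to one OBn and ortho to the other, while C3 is blocked between two OBn groups and C6 is activated by OMe alone, the same selectivity that turns 1,2,4-trimethoxybenzene into 2,4,5-trimethoxybenzaldehyde.

**Union and completion**

Step 10
Reactants: 11 1-(2-hydroxy-3,4,5,6-tetramethoxyphenyl)ethan-1-one; 18 2,4-bis(benzyloxy)-5-methoxybenzaldehyde
Product: 20 (E)-3-[2,4-bis(benzyloxy)-5-methoxyphenyl]-1-(2-hydroxy-3,4,5,6-tetramethoxyphenyl)prop-2-en-1-one, via aldol adduct 19 (not isolated)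
Conditions: KOH (50% aq, 10 equiv), EtOH/THF, rt, 48 h; then 1 M HCl, 0 °C
Reagents that add atoms: none
Why: In this Claisen–Schmidt (crossed aldol) condensation only 11 can form an enolate and only 18 is an aldehyde, racemic aldol 19 loses water by E1cB, and the conjugated E alkene is the thermodynamic product.

Step 11
Reactants: 20 (E)-3-[2,4-bis(benzyloxy)-5-methoxyphenyl]-1-(2-hydroxy-3,4,5,6-tetramethoxyphenyl)prop-2-en-1-one
Product: 23 2-[2,4-bis(benzyloxy)-5-methoxyphenyl]-5,6,7,8-tetramethoxy-4H-chromen-4-one, via flavanone 21 (not isolated), via 3-iodoflavanone 22 (not isolated)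
Conditions: I2 (10 mol %), DMSO, 120 °C, 3 h
Reagents that add atoms: none
Why: In this I2/DMSO oxidative cyclisation an intramolecular oxa-Michael addition closes ring C, alpha-iodination and loss of HI aromatise it, DMSO turns HI back into I2, and the transient stereocentres of 21 and 22 are erased.

Step 12
Reactants: 23 2-[2,4-bis(benzyloxy)-5-methoxyphenyl]-5,6,7,8-tetramethoxy-4H-chromen-4-one
Product: 24 2-(2,4-dihydroxy-5-methoxyphenyl)-5,6,7,8-tetramethoxy-4H-chromen-4-one (2',4'-dihydroxy-5,6,7,8,5'-pentamethoxyflavone, CNP0237834.0)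
Conditions: H2 (1 atm), 10% Pd/C, THF/MeOH 1:1, rt, stopped after uptake of 2 equiv H2
Reagents that add atoms: none
Why: Catalytic hydrogenolysis cleaves only the two aryl benzyl ethers under neutral conditions and spares the methyl ethers and the chromone C2–C3 double bond, whereas a Lewis-acid debenzylation would also remove the chelated 5-OMe.

**Compound list**
1 | 2,3,4-trimethoxybenzaldehyde | COc1ccc(C=O)c(OC)c1OC | starting material
2 | 2,3,4-trimethoxyphenyl formate | COc1ccc(OC=O)c(OC)c1OC | intermediate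
3 | 2,3,4-trimethoxyphenol | COc1ccc(O)c(OC)c1OC | intermediate
4 | 1,2,3,4-tetramethoxybenzene | COc1ccc(OC)c(OC)c1OC | intermediate
5 | N,N-dimethyl-(2,3,4,5-tetramethoxybenzylidene)iminium dichlorophosphate | C[N+](C)=Cc1cc(OC)c(OC)c(OC)c1OC.[O-]P(=O)(Cl)Cl | intermediate
6 | 2,3,4,5-tetramethoxybenzaldehyde | COc1cc(C=O)c(OC)c(OC)c1OC | intermediate
7 | 2,3,4,5-tetramethoxyphenyl formate | COc1cc(OC=O)c(OC)c(OC)c1OC | intermediate
8 | 2,3,4,5-tetramethoxyphenol | COc1cc(O)c(OC)c(OC)c1OC | intermediate
9 | 2,3,4,5-tetramethoxyphenyl acetate | COc1cc(OC(C)=O)c(OC)c(OC)c1OC | intermediate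
10 | difluoroboron chelate of 1-(2-hydroxy-3,4,5,6-tetramethoxyphenyl)ethan-1-one | CC1=[O+][B-](F)(F)Oc2c(OC)c(OC)c(OC)c(OC)c12 | intermediate
11 | 1-(2-hydroxy-3,4,5,6-tetramethoxyphenyl)ethan-1-one | CC(=O)c1c(O)c(OC)c(OC)c(OC)c1OC | intermediate
12 | 2,4-dihydroxybenzaldehyde | O=Cc1ccc(O)cc1O | starting material
13 | 2,4-bis(benzyloxy)benzaldehyde | O=Cc1ccc(OCc2ccccc2)cc1OCc1ccccc1 | intermediate
14 | 2,4-bis(benzyloxy)phenyl formate | O=COc1ccc(OCc2ccccc2)cc1OCc1ccccc1 | intermediate
15 | 2,4-bis(benzyloxy)phenol | Oc1ccc(OCc2ccccc2)cc1OCc1ccccc1 | intermediate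
16 | 2,4-bis(benzyloxy)-1-methoxybenzene | COc1ccc(OCc2ccccc2)cc1OCc1ccccc1 | intermediate
17 | N,N-dimethyl-[2,4-bis(benzyloxy)-5-methoxybenzylidene]iminium dichlorophosphate | C[N+](C)=Cc1cc(OC)c(OCc2ccccc2)cc1OCc1ccccc1.[O-]P(=O)(Cl)Cl | intermediate
18 | 2,4-bis(benzyloxy)-5-methoxybenzaldehyde | COc1cc(C=O)c(OCc2ccccc2)cc1OCc1ccccc1 | intermediate
19 | 3-[2,4-bis(benzyloxy)-5-methoxyphenyl]-3-hydroxy-1-(2-hydroxy-3,4,5,6-tetramethoxyphenyl)propan-1-one (racemic) | COc1cc(C(O)CC(=O)c2c(O)c(OC)c(OC)c(OC)c2OC)c(OCc2ccccc2)cc1OCc1ccccc1 | intermediate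
20 | (E)-3-[2,4-bis(benzyloxy)-5-methoxyphenyl]-1-(2-hydroxy-3,4,5,6-tetramethoxyphenyl)prop-2-en-1-one | COc1cc(/C=C/C(=O)c2c(O)c(OC)c(OC)c(OC)c2OC)c(OCc2ccccc2)cc1OCc1ccccc1 | intermediate
21 | 2-[2,4-bis(benzyloxy)-5-methoxyphenyl]-5,6,7,8-tetramethoxychroman-4-one (racemic) | COc1cc(C2CC(=O)c3c(OC)c(OC)c(OC)c(OC)c3O2)c(OCc2ccccc2)cc1OCc1ccccc1 | intermediate
22 | 2-[2,4-bis(benzyloxy)-5-methoxyphenyl]-3-iodo-5,6,7,8-tetramethoxychroman-4-one (racemic) | COc1cc(C2Oc3c(OC)c(OC)c(OC)c(OC)c3C(=O)C2I)c(OCc2ccccc2)cc1OCc1ccccc1 | intermediate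
23 | 2-[2,4-bis(benzyloxy)-5-methoxyphenyl]-5,6,7,8-tetramethoxy-4H-chromen-4-one | COc1cc(-c2cc(=O)c3c(OC)c(OC)c(OC)c(OC)c3o2)c(OCc2ccccc2)cc1OCc1ccccc1 | intermediate
24 | 2-(2,4-dihydroxy-5-methoxyphenyl)-5,6,7,8-tetramethoxy-4H-chromen-4-one (achiral) | COc1cc(-c2cc(=O)c3c(OC)c(OC)c(OC)c(OC)c3o2)c(O)cc1O | target

**Total step count:** 12.
**Longest linear sequence:** 8 steps (steps 1–5, then 10–12). The ring B branch adds 4 steps (steps 6–9) before it joins at step 10.

**Three steps most likely to fail**

Step 5, acylation of the last free carbon of a penta-oxygenated ring. The risks are BF3-induced loss of the methyl ether next to the new ketone, or an incomplete Fries rearrangement. The fallback sets out from 8 and comes back at 11, and it replaces electrophilic chemistry with anionic chemistry. Compound 8 is protected with MeOCH2Cl/i-Pr2NEt in CH2Cl2 as 1-(methoxymethoxy)-2,3,4,5-tetramethoxybenzene F1. n-BuLi in THF at 0 °C then removes the only ring proton, which lies between the acetal oxygen and an OMe group (directed ortho-metalation), giving [2-(methoxymethoxy)-3,4,5,6-tetramethoxyphenyl]lithium F2. Quenching with N-methoxy-N-methylacetamide, followed by aqueous NH4Cl, gives 1-[2-(methoxymethoxy)-3,4,5,6-tetramethoxyphenyl]ethan-1-one F3. Catalytic HCl in MeOH removes the acetal to give 11.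

Step 10, the aldol condensation. The aldehyde is electron-rich and ortho-substituted, the ketone is di-ortho-substituted, and conversion may be slow. Partial closure of 20 to 21 during work-up is harmless, because both compounds go on to 23 in step 11. The fallback sets out from 18 and 11 and comes back at 23, so it bypasses steps 10 and 11.
- Compound 18 is oxidised (NaClO2, NaH2PO4, 2-methyl-2-butene, t-BuOH/H2O) to 2,4-bis(benzyloxy)-5-methoxybenzoic acid F4.
- (COCl)2 with catalytic DMF converts F4 into 2,4-bis(benzyloxy)-5-methoxybenzoyl chloride F5.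
- Compound 11 is doubly deprotonated with LiN(SiMe3)2 (3 equiv, THF, −78 °C) to dilithium 2-(1-oxidoethenyl)-3,4,5,6-tetramethoxyphenolate F6.
- F6 is C-acylated by F5 in an intermolecular Claisen-type condensation to give 1-[2,4-bis(benzyloxy)-5-methoxyphenyl]-3-(2-hydroxy-3,4,5,6-tetramethoxyphenyl)propane-1,3-dione F7.
- Cyclodehydration with catalytic p-TsOH in refluxing toluene gives 23.

Step 11, the I2/DMSO oxidative cyclisation. At 120 °C traces of HI may attack the 5-OMe or a benzyl ether, or iodinate ring B. The fallback sets out from 20 and comes back at 23, and it separates ring closure from oxidation. NaOAc in refluxing EtOH closes 20 to flavanone 21, which is now isolated. Me3SiOTf/Et3N in CH2Cl2 at 0 °C gives 2-[2,4-bis(benzyloxy)-5-methoxyphenyl]-5,6,7,8-tetramethoxy-4-(trimethylsilyloxy)-2H-chromene F8. Pd(OAc)2 (1 equiv, MeCN, rt) then carries out a Saegusa–Ito dehydrogenation to 23 at room temperature without acid or halogen, and the divalent palladium ends as zerovalent palladium.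

**Further compounds**
F1 | step 5 | 1-(methoxymethoxy)-2,3,4,5-tetramethoxybenzene | COCOc1cc(OC)c(OC)c(OC)c1OC
F2 | step 5 | [2-(methoxymethoxy)-3,4,5,6-tetramethoxyphenyl]lithium | [Li]c1c(OCOC)c(OC)c(OC)c(OC)c1OC
F3 | step 5 | 1-[2-(methoxymethoxy)-3,4,5,6-tetramethoxyphenyl]ethan-1-one | COCOc1c(C(C)=O)c(OC)c(OC)c(OC)c1OC
F4 | step 10 | 2,4-bis(benzyloxy)-5-methoxybenzoic acid | COc1cc(C(=O)O)c(OCc2ccccc2)cc1OCc1ccccc1
F5 | step 10 | 2,4-bis(benzyloxy)-5-methoxybenzoyl chloride | COc1cc(C(=O)Cl)c(OCc2ccccc2)cc1OCc1ccccc1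
F6 | step 10 | dilithium 2-(1-oxidoethenyl)-3,4,5,6-tetramethoxyphenolate | [Li+].[Li+].C=C([O-])c1c([O-])c(OC)c(OC)c(OC)c1OC
F7 | step 10 | 1-[2,4-bis(benzyloxy)-5-methoxyphenyl]-3-(2-hydroxy-3,4,5,6-tetramethoxyphenyl)propane-1,3-dione | COc1cc(C(=O)CC(=O)c2c(O)c(OC)c(OC)c(OC)c2OC)c(OCc2ccccc2)cc1OCc1ccccc1
F8 | step 11 | 2-[2,4-bis(benzyloxy)-5-methoxyphenyl]-5,6,7,8-tetramethoxy-4-(trimethylsilyloxy)-2H-chromene (racemic) | COc1cc(C2C=C(O[Si](C)(C)C)c3c(OC)c(OC)c(OC)c(OC)c3O2)c(OCc2ccccc2)cc1OCc1ccccc1
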